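**Plan**

1. Atom labels (used throughout, independent of IUPAC locants): ring C1 (carbinol), C2, C3, C4 (CH3, Cl), C5 (Br), C6; chain C7(=CH2)–C8–C9–C10(OH)–C11(=CH2)CH3.
2. Cuts: C7=CH2 (Peterson) and C7–C8 (Grignard on a C7 aldehyde). C4–Cl and C5–Br are traced back through a C1–O–C4 bromoether to a C4=C5 alkene. The C1–O bond is then removed while C1–C5 is re-formed, which contracts the cyclohexene to a bicyclo[3.1.0]hexane. Last cuts are C4–CH3, the two carbene bonds C5–C1 and C5–C6, and C2–C3 (Claisen).
3. Enabling feature: in the six-membered ring, the tertiary carbinol C1, the methylene C6 and the alkene C4(CH3)=C5 make up a homoallylic alcohol. This is the water adduct of the cyclopropylcarbinyl cation of a 2-methylbicyclo[3.1.0]hexan-2-ol in which C1–C5 is the bond shared by the three- and five-membered rings.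
4. Forward order: acyclic diazoketone, then three- and five-membered rings together (step 5), six-membered ring by enlargement (step 7), temporary oxygen bridge (step 8), bridge reopened to the bromochloride (step 10), side chain joined at C7 (step 16), then methylene and deprotection.
5. Stereochemistry: C1 comes from the ligand-controlled cyclopropanation and is carried over by inversion in step 7. C5 and C4 come from anti bromoetherification directed by the C1 hydroxyl, followed by retentive chloride exchange. C10 comes from a Sharpless kinetic resolution, and union with this pure fragment turns any residual ring antipode into a separable diastereomer.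

Key step: step 7

Assumption: the bis(oxazoline) enantiomer that furnishes the (1S,5S) ketone 12 is the one used; both antipodes are commercial.

**Route**

Step 1
Reactants: 1 2-methylenepropane-1,3-diol; 2 4-methoxybenzyl chloride
Product: 3 2-{[(4-methoxybenzyl)oxy]methyl}prop-2-en-1-ol
Conditions: NaH (1.0 equiv), THF–DMF, 0 °C; 2, Bu4NI (cat.), 0 °C → rt
Reagents that add atoms: none
Why: Williamson etherification of the monoalkoxide of a symmetrical diol should give mainly the monoether, which is easily separated from diol and diether.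

Step 2
Reactants: 3 2-{[(4-methoxybenzyl)oxy]methyl}prop-2-en-1-ol; 4 triethyl orthoacetate
Product: 6 ethyl 4-{[(4-methoxybenzyl)oxy]methyl}pent-4-enoate, via allyl ketene acetal 5 (not isolated)
Conditions: 4 (excess), EtCO2H (cat.), 140 °C, EtOH distilled off
Reagents that add atoms: none
Why: Johnson–Claisen rearrangement, in which acid-catalysed exchange gives ketene acetal 5 and its [3,3] shift forms C2–C3 and leaves the 1,1-disubstituted alkene C1=C6.

Step 3
Reactants: 6 ethyl 4-{[(4-methoxybenzyl)oxy]methyl}pent-4-enoate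
Product: 7 4-{[(4-methoxybenzyl)oxy]methyl}pent-4-enoic acid
Conditions: LiOH, THF–MeOH–H2O, rt; then 1 M HCl to pH 3
Reagents that add atoms: lithium hydroxide, [Li+].[OH-]
Why: Ordinary ester saponification, to which the PMB ether and the alkene are inert.

Step 4
Reactants: 7 4-{[(4-methoxybenzyl)oxy]methyl}pent-4-enoic acid; 8 (trimethylsilyl)diazomethane
Product: 11 1-diazo-5-{[(4-methoxybenzyl)oxy]methyl}hex-5-en-2-one, via acid chloride 9 (not isolated), via C-silyl diazoketone 10 (not isolated)
Conditions: Me2C=C(Cl)NMe2, CH2Cl2, 0 °C; then 8, Et3N, MeCN–THF, 0 °C; aqueous work-up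
Reagents that add atoms: none
Why: Acylation of a diazoalkane (Arndt–Eistert-type diazoketone synthesis), in which the neutral chloroenamine activation releases no HCl, so the PMB ether and alkene are untouched, and the C-silyl group is lost on aqueous work-up.

Step 5
Reactants: 11 1-diazo-5-{[(4-methoxybenzyl)oxy]methyl}hex-5-en-2-one
Product: 12 (1S,5S)-5-{[(4-methoxybenzyl)oxy]methyl}bicyclo[3.1.0]hexan-2-one
Conditions: (CuOTf)2·C6H6 (cat.), 2,2'-isopropylidenebis(4-tert-butyl-2-oxazoline) (cat., using the enantiomer that gives (1S,5S)-12), CH2Cl2, slow addition of 11, rt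
Reagents that add atoms: none
Why: Intramolecular cyclopropanation by a monovalent-copper carbenoid forms C5–C1 and C5–C6; the three-atom tether allows only the cis-fused bicycle, and the C2-symmetric ligand selects one carbenoid face, fixing C1 and C5 together.

Step 6
Reactants: 12 (1S,5S)-5-{[(4-methoxybenzyl)oxy]methyl}bicyclo[3.1.0]hexan-2-one
Product: 13 (1S,2R,5S)-5-{[(4-methoxybenzyl)oxy]methyl}-2-methylbicyclo[3.1.0]hexan-2-ol
Conditions: MeMgBr, THF, −78 → 0 °C; aq. NH4Cl
Reagents that add atoms: methylmagnesium bromide, C[Mg]Br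
Why: Grignard 1,2-addition to a cyclopropyl ketone from the face away from the cyclopropane methylene should place the hydroxyl syn to it, and a minor epimer does no harm because this centre is erased in step 7.

Step 7
Reactants: 13 (1S,2R,5S)-5-{[(4-methoxybenzyl)oxy]methyl}-2-methylbicyclo[3.1.0]hexan-2-ol
Product: 14 (1S)-1-{[(4-methoxybenzyl)oxy]methyl}-4-methylcyclohex-3-en-1-ol
Conditions: HClO4 (dilute, aq.), THF–H2O, 0 °C → rt
Reagents that add atoms: water, O
Why: Protonation and loss of the C4 hydroxyl gives a tertiary cyclopropylcarbinyl cation whose charge is relayed through the bent C1–C5 bond, and water adds to C1 from the rear of that bond while it turns into the C4=C5 π bond (cyclopropylcarbinyl–homoallyl rearrangement). The closest known cases are the acid hydration of thujane-type alcohols to terpinen-4-ol and the solvolysis of 3,5-cyclosteroid 6-ols. The ring C1–C2–C3–C4–C5–C6 arises by enlargement, that is by fission of the zero bridge common to the three- and five-membered rings, and not by a cyclisation event. The C1 stereocentre is set by inversion at the quaternary cyclopropane carbon, so the configuration installed in step 5 becomes (S) in 14, while the C4 carbinol centre disappears. Fission of C1–C5 rather than C5–C6 follows from tertiary against primary charge development, and fidelity of the transfer is supported by the β-oxygen on C7, which disfavours a free planar C1 cation. Dilute acid and short contact are needed so that the new alkene is not protonated and trapped by the C1 hydroxyl and the PMB ether is kept.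

Step 8
Reactants: 14 (1S)-1-{[(4-methoxybenzyl)oxy]methyl}-4-methylcyclohex-3-en-1-ol
Product: 15 (1R,2R,4S)-2-bromo-4-{[(4-methoxybenzyl)oxy]methyl}-1-methyl-7-oxabicyclo[2.2.1]heptane (bromine endo)
Conditions: NBS, CH2Cl2, 0 °C, dark
Reagents that add atoms: N-bromosuccinimide, O=C1CCC(=O)N1Br
Why: Transannular bromoetherification, in which reversible bromonium formation is drained through the face opposite the C1 hydroxyl and the hydroxyl opens it at the tertiary C4 (Markovnikov, anti), so C4–O is cis and C5–Br trans to the C1 oxygen.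

Step 9
Reactants: 15 (1R,2R,4S)-2-bromo-4-{[(4-methoxybenzyl)oxy]methyl}-1-methyl-7-oxabicyclo[2.2.1]heptane
Product: 16 [(1S,3R,4R)-3-bromo-4-methyl-7-oxabicyclo[2.2.1]heptan-1-yl]methanol
Conditions: DDQ, CH2Cl2–pH 7 buffer, 0 °C → rt
Reagents that add atoms: none
Why: Oxidative PMB cleavage (hydride abstraction, then hydrolysis of the oxocarbenium ion), to which the bridged ether and the secondary bromide are inert.

Step 10
Reactants: 16 [(1S,3R,4R)-3-bromo-4-methyl-7-oxabicyclo[2.2.1]heptan-1-yl]methanol
Product: 19 (1S,3R,4R)-3-bromo-4-chloro-1-(hydroxymethyl)-4-methylcyclohexan-1-ol, via alkoxydichloroborane 17 (not isolated), via spiro chlorodioxaborolane 18 (not isolated)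
Conditions: BCl3 (CH2Cl2 solution), CH2Cl2, −78 → −20 °C; then H2O–THF, 0 °C
Reagents that add atoms: boron trichloride, ClB(Cl)Cl
Why: Proposed new method: the primary alcohol gives alkoxydichloroborane 17, whose boron binds the adjacent bridge oxygen in a five-membered chelate; the C4–O bond ionises (not C1–O, which stays in the chelate and sits next to the electron-poor C7–O–B carbon) with help from the nearly antiperiplanar endo bromine, and the resulting bromonium ion is opened at tertiary C4 by chloride passed from boron on the face the oxygen has just left, so two inversions add up to retention (Cl cis to C1–O, trans to Br) and dioxaborolane 18 is hydrolysed on work-up; the closest known reaction types are boron trihalide opening of 7-oxanorbornane bridges, chelation-directed ether cleavage by BCl3 and chloride opening of bromonium ions in alkene bromochlorination. The bridge is opened here, before any C7 carbonyl or side-chain alkene is present, so that Lewis-acid-induced carbonyl–ene closure and allylic ionisation cannot compete.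

Step 11
Reactants: 19 (1S,3R,4R)-3-bromo-4-chloro-1-(hydroxymethyl)-4-methylcyclohexan-1-ol
Product: 20 (1S,3R,4R)-3-bromo-4-chloro-1-hydroxy-4-methylcyclohexane-1-carbaldehyde
Conditions: IBX, DMSO, rt
Reagents that add atoms: none
Why: IBX oxidation of the primary alcohol, a reagent known to convert 1,2-diols into α-hydroxy carbonyl compounds without glycol fission, while the tertiary hydroxyl cannot react.

Step 12
Reactants: 21 3-bromopropan-1-ol
Product: 22 3-bromopropanal
Conditions: Dess–Martin periodinane, CH2Cl2, 0 °C → rt; dried solution used at once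
Reagents that add atoms: none
Why: Dess–Martin oxidation runs without base, which should prevent loss of HBr from the β-bromo aldehyde.

Step 13
Reactants: 22 3-bromopropanal; 23 isopropenylmagnesium bromide
Product: 24 rac-5-bromo-2-methylpent-1-en-3-ol
Conditions: 23 (THF solution), THF, −78 °C; aq. NH4Cl
Reagents that add atoms: none
Why: Grignard 1,2-addition at low temperature should outrun enolisation and elimination of the β-bromo aldehyde, and it forms C10–C11 in racemic form.

Step 14
Reactants: 24 rac-5-bromo-2-methylpent-1-en-3-ol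
Product: 25 (3R)-5-bromo-2-methylpent-1-en-3-ol
Conditions: Ti(OiPr)4 (cat.), L-(+)-DIPT (cat.), t-BuOOH (0.6 equiv), 4 Å MS, CH2Cl2, −20 °C
Reagents that add atoms: none
Why: Sharpless kinetic resolution, in which L-(+)-DIPT directs fast epoxidation of the (S)-alcohol, so running past half conversion should leave the (R)-alcohol in high enantiomeric purity and thereby set C10.

Step 15
Reactants: 25 (3R)-5-bromo-2-methylpent-1-en-3-ol
Product: 26 {[(3R)-5-bromo-2-methylpent-1-en-3-yl]oxy}(tert-butyl)dimethylsilane
Conditions: TBSOTf, 2,6-lutidine, CH2Cl2, −78 → 0 °C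
Reagents that add atoms: tert-butyldimethylsilyl triflate, CC(C)(C)[Si](C)(C)OS(=O)(=O)C(F)(F)F
Why: Silylation with the triflate and a hindered base protects C10–OH for the Grignard step without displacing the primary bromide.

Step 16
Reactants: 20 (1S,3R,4R)-3-bromo-4-chloro-1-hydroxy-4-methylcyclohexane-1-carbaldehyde; 26 {[(3R)-5-bromo-2-methylpent-1-en-3-yl]oxy}(tert-butyl)dimethylsilane
Product: 28 (1S,3R,4R)-3-bromo-1-[(4R)-4-(tert-butyldimethylsilyloxy)-1-hydroxy-5-methylhex-5-en-1-yl]-4-chloro-4-methylcyclohexan-1-ol (both C7 epimers), via Grignard reagent 27 (not isolated)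
Conditions: 26 (2.5 equiv), Mg, THF, rt → 40 °C; then 20, THF, −78 → −20 °C; aq. NH4Cl
Reagents that add atoms: none
Why: Grignard formation and 1,2-addition form C7–C8; one equivalent is spent on the C1 hydroxyl, the alkyl halides are inert at low temperature, and the new C7 carbinol centre is removed in step 17.

Step 17
Reactants: 28 (1S,3R,4R)-3-bromo-1-[(4R)-4-(tert-butyldimethylsilyloxy)-1-hydroxy-5-methylhex-5-en-1-yl]-4-chloro-4-methylcyclohexan-1-ol
Product: 29 (4R)-1-[(1S,3R,4R)-3-bromo-4-chloro-1-hydroxy-4-methylcyclohexyl]-4-(tert-butyldimethylsilyloxy)-5-methylhex-5-en-1-one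
Conditions: IBX, DMSO, rt
Reagents that add atoms: none
Why: IBX oxidation of the secondary alcohol of a secondary/tertiary 1,2-diol gives the α-ketol without C–C cleavage and leaves the silyl ether, alkene and halides alone.

Step 18
Reactants: 29 (4R)-1-[(1S,3R,4R)-3-bromo-4-chloro-1-hydroxy-4-methylcyclohexyl]-4-(tert-butyldimethylsilyloxy)-5-methylhex-5-en-1-one
Product: 30 (1S,3R,4R)-3-bromo-1-[(5R)-5-(tert-butyldimethylsilyloxy)-2-hydroxy-6-methyl-1-(trimethylsilyl)hept-6-en-2-yl]-4-chloro-4-methylcyclohexan-1-ol (both C7 epimers)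
Conditions: Me3SiCH2Li, CeCl3 (anhydrous), THF, −78 °C; then 29, −78 → 0 °C; aq. NH4Cl
Reagents that add atoms: (trimethylsilyl)methyllithium, [Li]C[Si](C)(C)C
Why: Organocerium variant of the Peterson addition, whose weakly basic, oxophilic reagent should add to the hindered, enolisable α-hydroxy ketone without attacking C–Br or C–Cl, and the C7 configuration is of no consequence.

Step 19
Reactants: 30 (1S,3R,4R)-3-bromo-1-[(5R)-5-(tert-butyldimethylsilyloxy)-2-hydroxy-6-methyl-1-(trimethylsilyl)hept-6-en-2-yl]-4-chloro-4-methylcyclohexan-1-ol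
Product: 31 (1S,3R,4R)-3-bromo-4-chloro-1-[(5R)-5-hydroxy-6-methylhepta-1,6-dien-2-yl]-4-methylcyclohexan-1-ol
Conditions: HF (48% aq.), MeCN, 0 °C → rt
Reagents that add atoms: none
Why: Acid-induced Peterson elimination (anti loss of Me3Si and the β-silicon-activated C7 hydroxyl) creates C7=CH2, and the same reagent cleaves the TBS ether, with no stereocentre touched.

**Compound list**

1 | 2-methylenepropane-1,3-diol | C=C(CO)CO | starting material
2 | 4-methoxybenzyl chloride | COc1ccc(CCl)cc1 | starting material
3 | 2-{[(4-methoxybenzyl)oxy]methyl}prop-2-en-1-ol | C=C(CO)COCc1ccc(OC)cc1 | intermediate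
4 | triethyl orthoacetate | CCOC(C)(OCC)OCC | starting material
5 | 1-ethoxyvinyl 2-{[(4-methoxybenzyl)oxy]methyl}allyl ether (allyl ketene acetal) | C=C(OCC)OCC(=C)COCc1ccc(OC)cc1 | intermediate
6 | ethyl 4-{[(4-methoxybenzyl)oxy]methyl}pent-4-enoate | CCOC(=O)CCC(=C)COCc1ccc(OC)cc1 | intermediate
7 | 4-{[(4-methoxybenzyl)oxy]methyl}pent-4-enoic acid | OC(=O)CCC(=C)COCc1ccc(OC)cc1 | intermediate
8 | (trimethylsilyl)diazomethane | C[Si](C)(C)C=[N+]=[N-] | starting material
9 | 4-{[(4-methoxybenzyl)oxy]methyl}pent-4-enoyl chloride | ClC(=O)CCC(=C)COCc1ccc(OC)cc1 | intermediate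
10 | 1-diazo-5-{[(4-methoxybenzyl)oxy]methyl}-1-(trimethylsilyl)hex-5-en-2-one | C[Si](C)(C)C(=[N+]=[N-])C(=O)CCC(=C)COCc1ccc(OC)cc1 | intermediate
11 | 1-diazo-5-{[(4-methoxybenzyl)oxy]methyl}hex-5-en-2-one | [N-]=[N+]=CC(=O)CCC(=C)COCc1ccc(OC)cc1 | intermediate
12 | (1S,5S)-5-{[(4-methoxybenzyl)oxy]methyl}bicyclo[3.1.0]hexan-2-one | COc1ccc(COC[C@@]23C[C@@H]2C(=O)CC3)cc1 | intermediate
13 | (1S,2R,5S)-5-{[(4-methoxybenzyl)oxy]methyl}-2-methylbicyclo[3.1.0]hexan-2-ol | COc1ccc(COC[C@@]23C[C@@H]2[C@](C)(O)CC3)cc1 | intermediate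
14 | (1S)-1-{[(4-methoxybenzyl)oxy]methyl}-4-methylcyclohex-3-en-1-ol | COc1ccc(COC[C@]2(O)CCC(C)=CC2)cc1 | intermediate
15 | (1R,2R,4S)-2-bromo-4-{[(4-methoxybenzyl)oxy]methyl}-1-methyl-7-oxabicyclo[2.2.1]heptane | COc1ccc(COC[C@@]23CC[C@@](C)(O2)[C@H](Br)C3)cc1 | intermediate
16 | [(1S,3R,4R)-3-bromo-4-methyl-7-oxabicyclo[2.2.1]heptan-1-yl]methanol | OC[C@@]12CC[C@@](C)(O1)[C@H](Br)C2 | intermediate
17 | {[(1S,3R,4R)-3-bromo-4-methyl-7-oxabicyclo[2.2.1]heptan-1-yl]methoxy}dichloroborane | ClB(Cl)OC[C@@]12CC[C@@](C)(O1)[C@H](Br)C2 | intermediate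
18 | (5S,7R,8R)-7-bromo-2,8-dichloro-8-methyl-1,3-dioxa-2-boraspiro[4.5]decane | ClB1OC[C@]2(O1)CC[C@@](C)(Cl)[C@H](Br)C2 | intermediate
19 | (1S,3R,4R)-3-bromo-4-chloro-1-(hydroxymethyl)-4-methylcyclohexan-1-ol | OC[C@]1(O)CC[C@@](C)(Cl)[C@H](Br)C1 | intermediate
20 | (1S,3R,4R)-3-bromo-4-chloro-1-hydroxy-4-methylcyclohexane-1-carbaldehyde | O=C[C@]1(O)CC[C@@](C)(Cl)[C@H](Br)C1 | intermediate
21 | 3-bromopropan-1-ol | OCCCBr | starting material
22 | 3-bromopropanal | O=CCCBr | intermediate
23 | isopropenylmagnesium bromide | C=C(C)[Mg]Br | starting material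
24 | rac-5-bromo-2-methylpent-1-en-3-ol | C=C(C)C(O)CCBr | intermediate
25 | (3R)-5-bromo-2-methylpent-1-en-3-ol | C=C(C)[C@H](O)CCBr | intermediate
26 | {[(3R)-5-bromo-2-methylpent-1-en-3-yl]oxy}(tert-butyl)dimethylsilane | C=C(C)[C@H](O[Si](C)(C)C(C)(C)C)CCBr | intermediate
27 | [(3R)-3-(tert-butyldimethylsilyloxy)-4-methylpent-4-en-1-yl]magnesium bromide | C=C(C)[C@H](O[Si](C)(C)C(C)(C)C)CC[Mg]Br | intermediate
28 | (1S,3R,4R)-3-bromo-1-[(4R)-4-(tert-butyldimethylsilyloxy)-1-hydroxy-5-methylhex-5-en-1-yl]-4-chloro-4-methylcyclohexan-1-ol, C7 epimers | C=C(C)[C@H](O[Si](C)(C)C(C)(C)C)CCC(O)[C@]1(O)CC[C@@](C)(Cl)[C@H](Br)C1 | intermediate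
29 | (4R)-1-[(1S,3R,4R)-3-bromo-4-chloro-1-hydroxy-4-methylcyclohexyl]-4-(tert-butyldimethylsilyloxy)-5-methylhex-5-en-1-one | C=C(C)[C@H](O[Si](C)(C)C(C)(C)C)CCC(=O)[C@]1(O)CC[C@@](C)(Cl)[C@H](Br)C1 | intermediate
30 | (1S,3R,4R)-3-bromo-1-[(5R)-5-(tert-butyldimethylsilyloxy)-2-hydroxy-6-methyl-1-(trimethylsilyl)hept-6-en-2-yl]-4-chloro-4-methylcyclohexan-1-ol, C7 epimers | C=C(C)[C@H](O[Si](C)(C)C(C)(C)C)CCC(O)(C[Si](C)(C)C)[C@]1(O)CC[C@@](C)(Cl)[C@H](Br)C1 | intermediate
31 | (1S,3R,4R)-3-bromo-4-chloro-1-[(5R)-5-hydroxy-6-methylhepta-1,6-dien-2-yl]-4-methylcyclohexan-1-ol | C=C(C)[C@H](O)CCC(=C)[C@]1(O)CC[C@@](C)(Cl)[C@H](Br)C1 | target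

**Step count**

Total steps: 19. Longest linear sequence: 15 (steps 1–11 and 16–19).

**Steps most likely to fail**

Step 10 (new method).
- What may go wrong: after C4–O ionisation the cation may lose a proton instead of taking up chloride. Chloride may strike bromine rather than carbon, so that BrCl is expelled and adds back without facial control. The bridge may also open on the C1 side.
- Fallback (known chemistry only), from 14 back to 19: DDQ removes the PMB group to give the diol (1S)-1-(hydroxymethyl)-4-methylcyclohex-3-en-1-ol F1. Treatment with 2,2-dimethoxypropane and PPTS ties up both hydroxyls as the acetonide (5S)-2,2,8-trimethyl-1,3-dioxaspiro[4.5]dec-7-ene F2.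
- Intermolecular anti, Markovnikov bromochlorination (NBS, Et4NCl, CH2Cl2, low temperature) should then give both anti adducts. The one with chlorine cis to the C1 oxygen, (5S,7R,8R)-7-bromo-8-chloro-2,2,8-trimethyl-1,3-dioxaspiro[4.5]decane F3, is separated by chromatography, and aqueous acetic acid frees 19.
- Tether control is given up here in exchange for a separation.

Step 7 (key step).
- What may go wrong: part of the material may pass through a free C1 cation, with erosion of enantiomeric purity. The β-oxygen may slow ring fission so much that the reaction stalls at reversible proton loss. The product alkene may be protonated and closed by the C1 hydroxyl, or the PMB ether may be lost.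
- Fallback (same bond changes, with an internal nucleophile in place of external water), from 13 back to 16: DDQ gives (1S,2R,5S)-5-(hydroxymethyl)-2-methylbicyclo[3.1.0]hexan-2-ol F4. Selective benzoylation of the primary hydroxyl gives [(1S,4R,5S)-4-hydroxy-4-methylbicyclo[3.1.0]hexan-1-yl]methyl benzoate F5.
- On acid ionisation the benzoate carbonyl oxygen closes on C1 from the rear of the C1–C5 bond (acyloxy neighbouring-group participation). Hydrolysis at the acyl carbon then leaves [(1S)-1-hydroxy-4-methylcyclohex-3-en-1-yl]methyl benzoate F6.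
- NBS gives [(1S,3R,4R)-3-bromo-4-methyl-7-oxabicyclo[2.2.1]heptan-1-yl]methyl benzoate F7, and K2CO3 in methanol returns 16.

Step 5.
- What may go wrong: facial discrimination of the unsubstituted keto-carbenoid may be insufficient, and oxonium ylide formation at the ether oxygen may compete.
- Fallback (stereospecific route from a resolved epoxide), from 6 back to 12: DIBAL-H gives 4-{[(4-methoxybenzyl)oxy]methyl}pent-4-enal F8. Corey–Chaykovsky methylenation (trimethylsulfonium iodide, NaH) gives rac-2-(3-{[(4-methoxybenzyl)oxy]methyl}but-3-en-1-yl)oxirane F9.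
- Hydrolytic kinetic resolution with (S,S)-(salen)Co(OAc) should leave (2S)-2-(3-{[(4-methoxybenzyl)oxy]methyl}but-3-en-1-yl)oxirane F10.
- LiTMP lithiates the terminal epoxide carbon, and the carbenoid adds to the alkene with full transfer of configuration to give (1S,2S,5S)-5-{[(4-methoxybenzyl)oxy]methyl}bicyclo[3.1.0]hexan-2-ol F11. Dess–Martin oxidation then gives 12.

**Further compounds**

F1 | step 10 | (1S)-1-(hydroxymethyl)-4-methylcyclohex-3-en-1-ol | OC[C@]1(O)CCC(C)=CC1
F2 | step 10 | (5S)-2,2,8-trimethyl-1,3-dioxaspiro[4.5]dec-7-ene | CC1(C)OC[C@]2(O1)CCC(C)=CC2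
F3 | step 10 | (5S,7R,8R)-7-bromo-8-chloro-2,2,8-trimethyl-1,3-dioxaspiro[4.5]decane | CC1(C)OC[C@]2(O1)CC[C@@](C)(Cl)[C@H](Br)C2
F4 | step 7 | (1S,2R,5S)-5-(hydroxymethyl)-2-methylbicyclo[3.1.0]hexan-2-ol | OC[C@@]12C[C@@H]1[C@](C)(O)CC2
F5 | step 7 | [(1S,4R,5S)-4-hydroxy-4-methylbicyclo[3.1.0]hexan-1-yl]methyl benzoate | O=C(OC[C@@]12C[C@@H]1[C@](C)(O)CC2)c3ccccc3
F6 | step 7 | [(1S)-1-hydroxy-4-methylcyclohex-3-en-1-yl]methyl benzoate | O=C(OC[C@]1(O)CCC(C)=CC1)c2ccccc2
F7 | step 7 | [(1S,3R,4R)-3-bromo-4-methyl-7-oxabicyclo[2.2.1]heptan-1-yl]methyl benzoate | O=C(OC[C@@]12CC[C@@](C)(O1)[C@H](Br)C2)c3ccccc3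
F8 | step 5 | 4-{[(4-methoxybenzyl)oxy]methyl}pent-4-enal | COc1ccc(COCC(=C)CCC=O)cc1
F9 | step 5 | rac-2-(3-{[(4-methoxybenzyl)oxy]methyl}but-3-en-1-yl)oxirane | COc1ccc(COCC(=C)CCC2CO2)cc1
F10 | step 5 | (2S)-2-(3-{[(4-methoxybenzyl)oxy]methyl}but-3-en-1-yl)oxirane | COc1ccc(COCC(=C)CC[C@H]2CO2)cc1
F11 | step 5 | (1S,2S,5S)-5-{[(4-methoxybenzyl)oxy]methyl}bicyclo[3.1.0]hexan-2-ol | COc1ccc(COC[C@@]23C[C@@H]2[C@@H](O)CC3)cc1
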